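Ring B (C5–C10) is read as a masked isoxazoline. The C8 carbonyl oxygen and the C11 hydroxyl are 1,3-related across C7, and C6=C7 is the leftover π bond of an allene. The key step is an intramolecular nitrile oxide cycloaddition onto the distal C7=C11 bond of a C5-allenyl group. It forms C7–C8 and O–C11 at once and closes ring B at the enone oxidation level, with both oxygen sites in place. The precursor is a monocyclic, trans-disubstituted cyclohexene (ring A) bearing CH=C=CMe2 on C5 and CH2CH=NOH on C10. N–O cleavage, α-face dihydroxylation of C3=C4, acylation and epoxide opening with HCl finish the synthesis.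

Key step: step 12

Remark: eudesmane numbering is used (ring A = C1–C5 and C10, ring B = C5–C10, C11–C13 = hydroxyisopropyl group, primes = acyl group); the enol ether geometry in 9–14 and the C6 carbinol centre in 12 and 13 are inconsequential mixtures, drawn as the E isomer and without a C6 descriptor.

Step 1
Reactants: 1 (E)-2-methylbut-2-en-1-ol
Product: 2 [(2R,3R)-2,3-dimethyloxiran-2-yl]methanol
Conditions: Ti(OiPr)4 (10 mol %), D-(−)-diethyl tartrate (12 mol %), t-BuOOH, 4 Å molecular sieves, CH2Cl2, −20 °C
Reagents that add atoms: tert-butyl hydroperoxide, CC(C)(C)OO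
Why: Sharpless asymmetric epoxidation of an E-trisubstituted allylic alcohol, in which the D-(−)-tartrate sets both epoxide carbons as (2R,3R).

Step 2
Reactants: 2 [(2R,3R)-2,3-dimethyloxiran-2-yl]methanol
Product: 3 (2S,3R)-2,3-dimethyloxirane-2-carboxylic acid
Conditions: RuCl3 (2 mol %), NaIO4, MeCN/EtOAc/H2O, rt
Reagents that add atoms: sodium periodate, [Na+].[O-]I(=O)(=O)=O
Why: RuO4-catalysed oxidation takes the primary alcohol to the acid and leaves the epoxide and its two stereocentres untouched (the C2 descriptor changes only through CIP priorities).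

Step 3
Reactants: 4 3-methylbut-3-en-2-one
Product: 5 3-methyl-2-(triisopropylsilyloxy)buta-1,3-diene
Conditions: TIPSOTf, Et3N, CH2Cl2, 0 °C
Reagents that add atoms: triisopropylsilyl trifluoromethanesulfonate, CC(C)[Si](C(C)C)(C(C)C)OS(=O)(=O)C(F)(F)F
Why: Soft enolisation of the methyl ketone (silyl enol ether formation) gives the 2-silyloxydiene, and no stereocentre is involved.

Step 4
Reactants: 5 3-methyl-2-(triisopropylsilyloxy)buta-1,3-diene; 6 methacrolein
Product: 7 (1S)-1,3-dimethyl-4-(triisopropylsilyloxy)cyclohex-3-ene-1-carbaldehyde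
Conditions: B-butyl oxazaborolidinone from N-tosyl-(S)-tryptophan and n-BuB(OH)2 (20 mol %), CH2Cl2/toluene, −78 °C
Reagents that add atoms: none
Why: Catalytic enantioselective Diels–Alder reaction that closes ring A, in which the silyloxy group directs the para orientation (C1–C2 and C5–C10 bonds) and the indole-shielded boron complex of s-cis methacrolein is attacked on one face only, which sets the quaternary centre C10.

Step 5
Reactants: 7 (1S)-1,3-dimethyl-4-(triisopropylsilyloxy)cyclohex-3-ene-1-carbaldehyde
Product: 8 (1S)-1,3-dimethyl-4-oxocyclohex-2-ene-1-carbaldehyde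
Conditions: Pd(OAc)2 (1.1 equiv), MeCN, 40 °C
Reagents that add atoms: none
Why: Saegusa–Ito oxidation, in which the oxo-π-allyl complex of divalent palladium at C4 loses a ring hydrogen from C5 by β-hydride elimination and gives the endocyclic C4=C5 enone without touching C10.

Step 6
Reactants: 8 (1S)-1,3-dimethyl-4-oxocyclohex-2-ene-1-carbaldehyde
Product: 9 (4S)-4-[(E)-2-methoxyethenyl]-2,4-dimethylcyclohex-2-en-1-one
Conditions: MeOCH2PPh3Cl, KN(SiMe3)2, THF, −78 to 0 °C
Reagents that add atoms: (methoxymethyl)triphenylphosphonium chloride, COC[P+](c1ccccc1)(c1ccccc1)c1ccccc1.[Cl-]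
Why: Wittig homologation is chemoselective for the non-enolisable aldehyde over the hindered conjugated ketone and stores C8 as a base-stable enol ether.

Step 7
Reactants: 9 (4S)-4-[(E)-2-methoxyethenyl]-2,4-dimethylcyclohex-2-en-1-one
Product: 10 (1S,4S)-4-[(E)-2-methoxyethenyl]-2,4-dimethylcyclohex-2-en-1-ol
Conditions: (R)-2-methyl-CBS-oxazaborolidine (20 mol %), catecholborane, toluene, −78 °C
Reagents that add atoms: none
Why: Corey–Bakshi–Shibata reduction, in which the catalyst treats the methyl-substituted alkene side as the large group and delivers hydride to the α face, so the C3 hydroxyl is β (S) under reagent control.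

Step 8
Reactants: 10 (1S,4S)-4-[(E)-2-methoxyethenyl]-2,4-dimethylcyclohex-2-en-1-ol
Product: 11 (3S,6S)-6-(but-2-yn-1-yloxy)-3-[(E)-2-methoxyethenyl]-1,3-dimethylcyclohex-1-ene
Conditions: NaH, 1-bromobut-2-yne, n-Bu4NI (cat.), THF/DMF, 0 °C to rt
Reagents that add atoms: 1-bromobut-2-yne, CC#CCBr
Why: Williamson ether synthesis of the secondary alkoxide with a reactive propargylic bromide keeps the C3 configuration.

Step 9
Reactants: 11 (3S,6S)-6-(but-2-yn-1-yloxy)-3-[(E)-2-methoxyethenyl]-1,3-dimethylcyclohex-1-ene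
Product: 13 1-{(1S,6R)-6-[(E)-2-methoxyethenyl]-2,6-dimethylcyclohex-2-en-1-yl}but-2-yn-1-yl acetate, via lithium propargylic alkoxide 12 (not isolated)
Conditions: n-BuLi, THF, −78 to −30 °C; then Ac2O, −78 °C to rt
Reagents that add atoms: acetic anhydride, CC(=O)OC(C)=O
Why: [2,3]-Wittig rearrangement, in which the propargyl-stabilised α-oxy carbanion migrates suprafacially from the β oxygen on C3 to the β face of C5 (H on C5 becomes α, cis to the C9 arm) while C3=C4 is unveiled, and the alkoxide is acetylated in the same flask.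

Step 10
Reactants: 13 1-{(1S,6R)-6-[(E)-2-methoxyethenyl]-2,6-dimethylcyclohex-2-en-1-yl}but-2-yn-1-yl acetate
Product: 14 (5S,6S)-5-[(E)-2-methoxyethenyl]-1,5-dimethyl-6-(3-methylbuta-1,2-dien-1-yl)cyclohex-1-ene
Conditions: Me2CuLi (from MeLi and CuI), Et2O, −30 to 0 °C
Reagents that add atoms: lithium dimethylcuprate, [Li+].C[Cu-]C
Why: Anti-SN2' displacement of a propargylic acetate by a cuprate gives the allene, which has no axial chirality because C11 ends up with two methyl groups, so both C6 epimers converge.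

Step 11
Reactants: 14 (5S,6S)-5-[(E)-2-methoxyethenyl]-1,5-dimethyl-6-(3-methylbuta-1,2-dien-1-yl)cyclohex-1-ene
Product: 16 (E)-oxime of 2-[(1R,2R)-1,3-dimethyl-2-(3-methylbuta-1,2-dien-1-yl)cyclohex-3-en-1-yl]acetaldehyde, via aldehyde 15 (not isolated)
Conditions: NH2OH·HCl, THF/H2O, rt to 40 °C
Reagents that add atoms: hydroxylamine hydrochloride, NO.Cl; water, O (oxygen of transient 15 only)
Why: The mildly acidic hydroxylamine salt hydrolyses the enol ether and condenses with the released aldehyde (oxime formation) without touching the allene or C3=C4.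

Step 12
Reactants: 16 (E)-oxime of 2-[(1R,2R)-1,3-dimethyl-2-(3-methylbuta-1,2-dien-1-yl)cyclohex-3-en-1-yl]acetaldehyde
Product: 18 tricyclic 4-alkylidene-2-isoxazoline (5R,10R)-eudesma-3,6-diene bridged C8=N–O–C11, via nitrile oxide 17 (not isolated)
Conditions: PhI(OAc)2, CF3CO2H (cat.), MeOH, 0.005 M, 0 °C to rt
Reagents that add atoms: none
Why: PhI(OAc)2 dehydrogenates the aldoxime to nitrile oxide 17, whose carbon (C8) and oxygen add in a concerted [3+2] cycloaddition across the distal C7=C11 bond of the allene, so that C7–C8 and O–C11 form together and the untouched C6=C7 bond ends up inside the new ring, conjugated with C8=N. The closest known reaction types are the intramolecular nitrile oxide–olefin cycloaddition and the addition of nitrile oxides to 1,1-dialkylallenes, which gives 4-alkylidene-2-isoxazolines. Ring B closes in a 6-exo sense with respect to the reacting C7=C11 bond (C8 reaches the central allene carbon through the C9–C10–C5–C6 tether), and the temporary five-membered isoxazoline is fused to it along C7–C8. No new stereocentre arises (C7 and C8 are sp2 and C11 carries two methyl groups), and C5 and C10 are spectators, so the trans ring fusion is inherited from the diequatorial side chains of 16. The step needs site selectivity for the distal over the proximal allene bond and over C3=C4, with oxygen going to C11: the distal π orbital lies in the plane of the C5–C6 bond and points at the dipole, it is the more electron-rich bond, and oxygen lands on the carbon that best bears positive charge, whereas attack at C6 would build a strained trans-fused five-membered ring and attack at C3=C4 needs the diaxial conformer and a bridged transition state. High dilution suppresses dimerisation of the dipole.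

Step 13
Reactants: 18 tricyclic 4-alkylidene-2-isoxazoline (5R,10R)-eudesma-3,6-diene bridged C8=N–O–C11
Product: 20 (4aR,8aR)-3-(2-hydroxypropan-2-yl)-5,8a-dimethyl-4a,7,8,8a-tetrahydronaphthalen-2(1H)-one, via hydroxy imine 19 (not isolated)
Conditions: Mo(CO)6, MeCN/H2O, 80 °C
Reagents that add atoms: water, O
Why: Reductive N–O cleavage of an isoxazoline by Mo(CO)6 in wet acetonitrile spares both alkenes, and hydrolysis of the conjugated imine releases the C8 ketone next to the free C11 alcohol.

Step 14
Reactants: 20 (4aR,8aR)-3-(2-hydroxypropan-2-yl)-5,8a-dimethyl-4a,7,8,8a-tetrahydronaphthalen-2(1H)-one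
Product: 21 (3R,4S,5R,10R)-3α,4α,11-trihydroxyeudesm-6-en-8-one
Conditions: OsO4 (5 mol %), N-methylmorpholine N-oxide, acetone/H2O, 0 °C
Reagents that add atoms: N-methylmorpholine N-oxide, C[N+]1([O-])CCOCC1; water, O
Why: Upjohn dihydroxylation picks the electron-rich C3=C4 bond over the hindered enone, and OsO4 approaches the α face opposite to the axial C10 methyl group, which sets C3 and C4 as the 3α,4α-cis-diol.

Step 15
Reactants: 21 (3R,4S,5R,10R)-3α,4α,11-trihydroxyeudesm-6-en-8-one; 3 (2S,3R)-2,3-dimethyloxirane-2-carboxylic acid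
Product: 22 3α-[(2S,3R)-2,3-dimethyloxirane-2-carbonyloxy]-4α,11-dihydroxyeudesm-6-en-8-one
Conditions: DCC, DMAP, CH2Cl2, 0 °C to rt
Reagents that add atoms: none
Why: Steglich esterification acylates only the secondary C3 hydroxyl because the C4 and C11 hydroxyls are tertiary, and no stereocentre is affected.

Step 16
Reactants: 22 3α-[(2S,3R)-2,3-dimethyloxirane-2-carbonyloxy]-4α,11-dihydroxyeudesm-6-en-8-one
Product: 23 CNP0288516.1, 3α-[(2R,3S)-3-chloro-2-hydroxy-2-methylbutanoyloxy]-4α,11-dihydroxyeudesm-6-en-8-one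
Conditions: HCl (1 M in Et2O), CH2Cl2, −20 °C
Reagents that add atoms: hydrogen chloride, Cl
Why: Acid-promoted epoxide opening, in which chloride attacks the secondary carbon C3' in an SN2 manner with inversion (3'R to 3'S) because the tertiary C2' is deactivated by the ester carbonyl, while C2' keeps its C–O bond.

Compound list
1 | (E)-2-methylbut-2-en-1-ol | C/C=C(\C)CO | starting material
2 | [(2R,3R)-2,3-dimethyloxiran-2-yl]methanol | C[C@H]1O[C@]1(C)CO | intermediate
3 | (2S,3R)-2,3-dimethyloxirane-2-carboxylic acid | C[C@H]1O[C@]1(C)C(=O)O | intermediate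
4 | 3-methylbut-3-en-2-one | CC(=O)C(C)=C | starting material
5 | 3-methyl-2-(triisopropylsilyloxy)buta-1,3-diene | C=C(C)C(=C)O[Si](C(C)C)(C(C)C)C(C)C | intermediate
6 | methacrolein | C=C(C)C=O | starting material
7 | (1S)-1,3-dimethyl-4-(triisopropylsilyloxy)cyclohex-3-ene-1-carbaldehyde | O=C[C@]1(C)CC(C)=C(O[Si](C(C)C)(C(C)C)C(C)C)CC1 | intermediate
8 | (1S)-1,3-dimethyl-4-oxocyclohex-2-ene-1-carbaldehyde | O=C[C@]1(C)C=C(C)C(=O)CC1 | intermediate
9 | (4S)-4-[(E)-2-methoxyethenyl]-2,4-dimethylcyclohex-2-en-1-one | CO/C=C/[C@]1(C)C=C(C)C(=O)CC1 | intermediate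
10 | (1S,4S)-4-[(E)-2-methoxyethenyl]-2,4-dimethylcyclohex-2-en-1-ol | CO/C=C/[C@]1(C)C=C(C)[C@@H](O)CC1 | intermediate
11 | (3S,6S)-6-(but-2-yn-1-yloxy)-3-[(E)-2-methoxyethenyl]-1,3-dimethylcyclohex-1-ene | CO/C=C/[C@]1(C)C=C(C)[C@@H](OCC#CC)CC1 | intermediate
12 | lithium propargylic alkoxide from the [2,3]-shift (lithium salt of the alcohol of 13) | CO/C=C/[C@@]1(C)CCC=C(C)[C@@H]1C([O-])C#CC.[Li+] | intermediate
13 | 1-{(1S,6R)-6-[(E)-2-methoxyethenyl]-2,6-dimethylcyclohex-2-en-1-yl}but-2-yn-1-yl acetate | CO/C=C/[C@@]1(C)CCC=C(C)[C@@H]1C(OC(C)=O)C#CC | intermediate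
14 | (5S,6S)-5-[(E)-2-methoxyethenyl]-1,5-dimethyl-6-(3-methylbuta-1,2-dien-1-yl)cyclohex-1-ene | CO/C=C/[C@@]1(C)CCC=C(C)[C@@H]1C=C=C(C)C | intermediate
15 | 2-[(1R,2R)-1,3-dimethyl-2-(3-methylbuta-1,2-dien-1-yl)cyclohex-3-en-1-yl]acetaldehyde | O=CC[C@@]1(C)CCC=C(C)[C@@H]1C=C=C(C)C | intermediate
16 | (E)-oxime of 15 | O/N=C/C[C@@]1(C)CCC=C(C)[C@@H]1C=C=C(C)C | intermediate
17 | nitrile oxide derived from 16 | [O-][N+]#CC[C@@]1(C)CCC=C(C)[C@@H]1C=C=C(C)C | intermediate
18 | tricyclic 4-alkylidene-2-isoxazoline, (5R,10R)-eudesma-3,6-diene bridged C8=N–O–C11 | CC1(C)ON=C2C1=C[C@H]1C(C)=CCC[C@]1(C)C2 | intermediate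
19 | 11-hydroxyeudesma-3,6-dien-8-imine | CC(C)(O)C1=C[C@H]2C(C)=CCC[C@]2(C)CC1=N | intermediate
20 | (4aR,8aR)-3-(2-hydroxypropan-2-yl)-5,8a-dimethyl-4a,7,8,8a-tetrahydronaphthalen-2(1H)-one (11-hydroxyeudesma-3,6-dien-8-one) | CC(C)(O)C1=C[C@H]2C(C)=CCC[C@]2(C)CC1=O | intermediate
21 | (3R,4S,5R,10R)-3α,4α,11-trihydroxyeudesm-6-en-8-one | O[C@@H]1CC[C@]2(C)CC(=O)C(C(C)(C)O)=C[C@H]2[C@]1(C)O | intermediate
22 | 3α-[(2S,3R)-2,3-dimethyloxirane-2-carbonyloxy]-4α,11-dihydroxyeudesm-6-en-8-one | C[C@H]1O[C@]1(C)C(=O)O[C@@H]1CC[C@]2(C)CC(=O)C(C(C)(C)O)=C[C@H]2[C@]1(C)O | intermediate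
23 | CNP0288516.1, 3α-[(2R,3S)-3-chloro-2-hydroxy-2-methylbutanoyloxy]-4α,11-dihydroxyeudesm-6-en-8-one | C[C@H](Cl)[C@](C)(O)C(=O)O[C@@H]1CC[C@]2(C)CC(=O)C(C(C)(C)O)=C[C@H]2[C@]1(C)O | target

Total step count: 16. Longest linear sequence: 14 (steps 3–16).

Steps most likely to fail

1. Step 12 (key step).
- What may go wrong: cycloaddition at the proximal allene bond or across C3=C4, or dimerisation of the dipole before ring closure.
- Fallback: it sets out from 14 and comes back at 20. Enol ether 14 is hydrolysed with oxalic acid in wet THF to aldehyde 15, which is now isolated. Me2AlCl in CH2Cl2 at −78 °C then closes ring B by an intramolecular carbonyl-ene reaction: C7 of the C7=C11 bond attacks C8 and a methyl group on C11 gives up hydrogen. This gives eudesma-3,6,11-trien-8-ol F1. Dess–Martin periodinane oxidises it to eudesma-3,6,11-trien-8-one F2. Mukaiyama hydration of the 1,1-disubstituted C11=C12 bond (Mn(dpm)3, PhSiH3, O2, i-PrOH, then P(OEt)3) gives 20.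

2. Step 9.
- What may go wrong: a competing [1,2]-shift, deprotonation at the alkyne methyl group, or sluggish rearrangement because the new bond forms next to the quaternary C10.
- Fallback: it sets out from 10 and comes back at 13. Alcohol 10 is alkylated with KH and Bu3SnCH2I to the tributylstannylmethyl ether F3. Tin–lithium exchange with n-BuLi at −78 °C triggers a Wittig–Still rearrangement of the unstabilised carbanion, again suprafacial, to the primary homoallylic alcohol F4. Dess–Martin periodinane gives the β,γ-unsaturated aldehyde F5, which is used at once at low temperature. Addition of 1-propynylmagnesium bromide followed by a quench with Ac2O gives 13.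

3. Step 16.
- What may go wrong: acid-induced ionisation or dehydration at the tertiary C4 or C11 alcohols, or opening at the wrong epoxide carbon on the full molecule.
- Fallback: it sets out from 3 (together with 21) and comes back at 23. Epoxy acid 3 is opened first with HCl in Et2O to (2R,3S)-3-chloro-2-hydroxy-2-methylbutanoic acid F6. Its tertiary hydroxyl is too hindered to compete, so F6 is coupled directly with triol 21 under Shiina conditions (2-methyl-6-nitrobenzoic anhydride, DMAP, Et3N, CH2Cl2) to give 23.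

Further compounds
F1 | step 12 | eudesma-3,6,11-trien-8-ol (C8 epimers) | CC(=C)C1=C[C@H]2C(C)=CCC[C@]2(C)CC1O
F2 | step 12 | eudesma-3,6,11-trien-8-one | CC(=C)C1=C[C@H]2C(C)=CCC[C@]2(C)CC1=O
F3 | step 9 | tributylstannylmethyl ether of 10 | CO/C=C/[C@]1(C)C=C(C)[C@@H](OC[Sn](CCCC)(CCCC)CCCC)CC1
F4 | step 9 | {6-[(E)-2-methoxyethenyl]-2,6-dimethylcyclohex-2-en-1-yl}methanol, ring configuration as in 13 | CO/C=C/[C@@]1(C)CCC=C(C)[C@@H]1CO
F5 | step 9 | 6-[(E)-2-methoxyethenyl]-2,6-dimethylcyclohex-2-ene-1-carbaldehyde, ring configuration as in 13 | CO/C=C/[C@@]1(C)CCC=C(C)[C@@H]1C=O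
F6 | step 16 | (2R,3S)-3-chloro-2-hydroxy-2-methylbutanoic acid | C[C@H](Cl)[C@](C)(O)C(=O)O
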